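**Retrosynthetic overview**

1. Target 15 ⇐ aldehyde 12 (Julia–Kocienski ethylidenation gives the E-propenyl group) ⇐ nitrile 10 (partial reduction with iBu2AlH).
2. 10 ⇐ (R)-allylic alcohol 5 + fluoro-iodo-benzonitrile 7 in one flask: O1–C7a by SNAr, then C3a–C3 by 5-exo aryl radical closure. Ring B is the only ring formed; ring A and the trimethoxyphenyl ring are bought.
3. Enabling feature: C7a of ring A is para to C5, so carrying the C5 propenyl carbon as a nitrile makes a C7a–F bond SNAr-active. C3a, next to it and para to the C6 methoxy group, takes iodine by SEAr. The O1–C2–C3 unit of ring B is a 1-arylallyl alcohol whose =CH2 becomes the C3 methyl group.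
4. 5 ⇐ lipase resolution of racemic acetate 4 ⇐ 3,4,5-trimethoxybenzaldehyde 1 + vinylmagnesium bromide 2; 7 ⇐ iodination of 4-fluoro-2-methoxybenzonitrile 6.
5. Stereochemistry: C2 is selected in the enzymatic resolution; C3 is relayed from C2 in the ring closure (2,3-trans).

Key step: step 4

Assumption: sulfone 13 is treated as a purchasable reagent (otherwise it is made from 1-phenyl-1H-tetrazole-5-thiol by S-ethylation and oxidation); atoms are numbered as in 2,3-dihydro-1-benzofuran, ring A being the benzo ring and ring B the dihydrofuran ring.

**Route**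

Step 1
Reactants: 1 3,4,5-trimethoxybenzaldehyde; 2 vinylmagnesium bromide
Product: 4 rac-1-(3,4,5-trimethoxyphenyl)prop-2-en-1-yl acetate, via bromomagnesium alkoxide 3 (not isolated)
Conditions: THF, –20 → 0 °C; then Ac2O, 0 °C → rt
Reagents that add atoms: acetic anhydride, CC(=O)OC(C)=O
Why: Grignard 1,2-addition to the aldehyde followed by O-acylation of the magnesium alkoxide in the same flask should give the racemic allylic acetate directly; no stereocontrol is needed here.

Step 2
Reactants: 4 rac-1-(3,4,5-trimethoxyphenyl)prop-2-en-1-yl acetate
Product: 5 (R)-1-(3,4,5-trimethoxyphenyl)prop-2-en-1-ol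
Conditions: Candida antarctica lipase B (immobilised), phosphate buffer pH 7, MTBE, 30 °C, stopped before half conversion
Reagents that add atoms: none
Why: Enzymatic kinetic resolution by lipase-catalysed ester hydrolysis: by the Kazlauskas rule (aryl as large, vinyl as medium substituent) the serine hydrolase should cleave the R acetate much faster than its enantiomer, so the carbinol centre that becomes C2 of the target is selected here.

Step 3
Reactants: 6 4-fluoro-2-methoxybenzonitrile
Product: 7 4-fluoro-5-iodo-2-methoxybenzonitrile
Conditions: N-iodosuccinimide, CF3CO2H, cat. H2SO4, rt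
Reagents that add atoms: N-iodosuccinimide, O=C1CCC(=O)N1I
Why: Electrophilic aromatic iodination should go to C5 of the benzonitrile, the one position that is para to the methoxy group, ortho to fluorine, meta to the nitrile and not flanked by two substituents.

Step 4
Reactants: 5 (R)-1-(3,4,5-trimethoxyphenyl)prop-2-en-1-ol; 7 4-fluoro-5-iodo-2-methoxybenzonitrile
Product: 10 (2R,3R)-6-methoxy-3-methyl-2-(3,4,5-trimethoxyphenyl)-2,3-dihydro-1-benzofuran-5-carbonitrile, via potassium alkoxide 8 (not isolated), via aryl allyl ether 9 (not isolated)
Conditions: KN(SiMe3)2 (slightly less than 1 equiv), THF, –40 °C; then 7 (slight excess), –40 → 0 °C, dark; then, same flask, Bu3SnH, Et3B (cat.), air, 0 °C → rt, dilute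
Reagents that add atoms: none
Why: Alkoxide 8 displaces fluoride from 7 by addition–elimination through a Meisenheimer adduct stabilised by the para nitrile, which forms the O1–C7a bond without touching the carbinol carbon, so C2 keeps its R configuration; Bu3Sn• (started by Et3B and O2) then takes the iodine atom from 9, and the aryl σ-radical at C3a adds to the inner alkene carbon to form the C3a–C3 bond before Bu3SnH reduces the primary radical to the C3 methyl group. The closest known reactions are the SNAr etherification of 4-fluorobenzonitriles with secondary potassium alkoxides and the tin hydride cyclisation of 2-iodophenyl allyl ethers to 3-methyl-2,3-dihydrobenzofurans. Ring B closes in the 5-exo-trig mode. The new stereocentre C3 is under substrate control: in the chair-like transition state of the Beckwith–Houk type the C2 aryl group sits pseudo-equatorial and the =CH2 terminus turns away from it, so the methyl group should end up trans to the aryl group (3R). The step needs site selectivity (O at C7a, C at C3a), exo over endo closure and trans over cis facial selectivity: the first is fixed by where fluorine and iodine stand in 7 and by the nitrile activating only the C–F bond, the second by the kinetic preference of aryl radicals for 5-exo attack, the third by the C2 substituent and the low temperature that Et3B initiation allows. Direct reduction of the aryl radical and a 1,4-hydrogen shift from C2–H should not compete with a cyclisation this fast.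

Step 5
Reactants: 10 (2R,3R)-6-methoxy-3-methyl-2-(3,4,5-trimethoxyphenyl)-2,3-dihydro-1-benzofuran-5-carbonitrile
Product: 12 (2R,3R)-6-methoxy-3-methyl-2-(3,4,5-trimethoxyphenyl)-2,3-dihydro-1-benzofuran-5-carbaldehyde, via N-aluminio aldimine 11 (not isolated)
Conditions: iBu2AlH, CH2Cl2, –78 °C; then aq. KNaC4H4O6 (potassium sodium tartrate), rt
Reagents that add atoms: water, O
Why: Partial reduction of an aryl nitrile with iBu2AlH should stop at the N-aluminio aldimine, which is hydrolysed to the aldehyde on work-up; the ethers and both stereocentres are inert to the hydride.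

Step 6
Reactants: 12 (2R,3R)-6-methoxy-3-methyl-2-(3,4,5-trimethoxyphenyl)-2,3-dihydro-1-benzofuran-5-carbaldehyde; 13 5-(ethylsulfonyl)-1-phenyl-1H-tetrazole
Product: 15 (2R,3R)-6-methoxy-3-methyl-5-[(E)-prop-1-en-1-yl]-2-(3,4,5-trimethoxyphenyl)-2,3-dihydro-1-benzofuran, via potassium sulfonyl carbanion 14 (not isolated)
Conditions: 13, KN(SiMe3)2, DME, –60 °C; then 12, –60 °C → rt
Reagents that add atoms: none
Why: Julia–Kocienski olefination: the metalated tetrazolyl sulfone adds to the aldehyde, and Smiles rearrangement with loss of SO2 and the tetrazololate should give the alkene with the E geometry expected for aryl aldehydes under potassium/DME conditions; no stereocentre is touched.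

**Compound list**

1 | 3,4,5-trimethoxybenzaldehyde | COc1cc(C=O)cc(OC)c1OC | starting material
2 | vinylmagnesium bromide | C=C[Mg]Br | starting material
3 | bromomagnesium rac-1-(3,4,5-trimethoxyphenyl)prop-2-en-1-olate | C=CC(O[Mg]Br)c1cc(OC)c(OC)c(OC)c1 | intermediate
4 | rac-1-(3,4,5-trimethoxyphenyl)prop-2-en-1-yl acetate | C=CC(OC(C)=O)c1cc(OC)c(OC)c(OC)c1 | intermediate
5 | (R)-1-(3,4,5-trimethoxyphenyl)prop-2-en-1-ol | C=C[C@@H](O)c1cc(OC)c(OC)c(OC)c1 | intermediate
6 | 4-fluoro-2-methoxybenzonitrile | COc1cc(F)ccc1C#N | starting material
7 | 4-fluoro-5-iodo-2-methoxybenzonitrile | COc1cc(F)c(I)cc1C#N | intermediate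
8 | potassium (R)-1-(3,4,5-trimethoxyphenyl)prop-2-en-1-olate | C=C[C@@H]([O-])c1cc(OC)c(OC)c(OC)c1.[K+] | intermediate
9 | 5-iodo-2-methoxy-4-{[(1R)-1-(3,4,5-trimethoxyphenyl)prop-2-en-1-yl]oxy}benzonitrile | C=C[C@@H](Oc1cc(OC)c(C#N)cc1I)c1cc(OC)c(OC)c(OC)c1 | intermediate
10 | (2R,3R)-6-methoxy-3-methyl-2-(3,4,5-trimethoxyphenyl)-2,3-dihydro-1-benzofuran-5-carbonitrile (2,3-trans) | N#Cc1cc2c(cc1OC)O[C@@H](c1cc(OC)c(OC)c(OC)c1)[C@@H]2C | intermediate
11 | N-(diisobutylaluminio) aldimine derived from nitrile 10 | CC(C)C[Al](CC(C)C)N=Cc1cc2c(cc1OC)O[C@@H](c1cc(OC)c(OC)c(OC)c1)[C@@H]2C | intermediate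
12 | (2R,3R)-6-methoxy-3-methyl-2-(3,4,5-trimethoxyphenyl)-2,3-dihydro-1-benzofuran-5-carbaldehyde | O=Cc1cc2c(cc1OC)O[C@@H](c1cc(OC)c(OC)c(OC)c1)[C@@H]2C | intermediate
13 | 5-(ethylsulfonyl)-1-phenyl-1H-tetrazole | CCS(=O)(=O)c1nnnn1-c1ccccc1 | starting material
14 | potassium 1-[(1-phenyl-1H-tetrazol-5-yl)sulfonyl]ethan-1-ide | C[CH-]S(=O)(=O)c1nnnn1-c1ccccc1.[K+] | intermediate
15 | (2R,3R)-6-methoxy-3-methyl-5-[(E)-prop-1-en-1-yl]-2-(3,4,5-trimethoxyphenyl)-2,3-dihydro-1-benzofuran (CNP0122299.1) | C/C=C/c1cc2c(cc1OC)O[C@@H](c1cc(OC)c(OC)c(OC)c1)[C@@H]2C | target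

**Step count and risks**

Total step count: 6. Longest linear sequence: 5 steps (steps 1, 2, 4, 5, 6 from aldehyde 1); step 3 is a one-step branch.

Steps most likely to fail:

Step 4. Before fluoride displacement is complete, the potassium allylic alkoxide may isomerise to the ketone enolate, and unconsumed base may deprotonate the doubly activated C2–H of ether 9; both cost material and optical purity. In the second stage the facial selectivity of the 5-exo closure may be too low, leaving the 2,3-cis epimer to be separated. The fallback makes the ether oxygen–C2 bond instead of the O1–C7a bond, under neutral conditions and from the other enantiomer. It sets out from 4 and 7. The lipase hydrolysis of 4 is run past half conversion, and the remaining (S)-1-(3,4,5-trimethoxyphenyl)prop-2-en-1-yl acetate F1 is methanolysed (K2CO3, MeOH) to (S)-1-(3,4,5-trimethoxyphenyl)prop-2-en-1-ol F2. Compound 7 is converted with KOH in DMSO/water into 4-hydroxy-5-iodo-2-methoxybenzonitrile F3. Mitsunobu coupling of F2 and F3 (PPh3, diisopropyl azodicarboxylate, toluene, 0 °C) should give 9 with inversion at the carbinol carbon. The fallback comes back to the route at 9, which is then isolated, purified and cyclised with Bu3SnH/Et3B/air at low temperature to 10; this also gives the best chance of a high trans preference.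

Step 2. The enzyme may discriminate poorly between the enantiomers of this bulky trimethoxyaryl acetate, or background solvolysis of the activated allylic acetate in buffer may give racemic alcohol, so that 5 is not optically pure. The fallback replaces resolution by catalytic asymmetric synthesis. It sets out from 1: Zn(CH=CH2)2 (from 2 and ZnCl2) is added in toluene at 0 °C with a catalytic chiral β-amino alcohol of the 3-exo-(dimethylamino)isoborneol type, in the enantiomeric form that delivers the vinyl group to the Re face of the aldehyde. It comes back to the route at 5 and makes no new compound (F0).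

Step 6. The olefination may be incompletely E-selective, giving some Z alkene that is hard to remove, or addition to the electron-rich aldehyde may be sluggish. The fallback is addition followed by elimination under thermodynamic control. It sets out from 12: C2H5MgBr (THF, 0 °C) should give 1-[(2R,3R)-6-methoxy-3-methyl-2-(3,4,5-trimethoxyphenyl)-2,3-dihydro-1-benzofuran-5-yl]propan-1-ol F4 as a mixture of carbinol epimers. Dehydration with catalytic pyridinium p-toluenesulfonate in toluene at 80 °C over molecular sieves goes through the benzylic cation stabilised by the ortho methoxy group and the para ring oxygen, and should give the conjugated E alkene. It comes back to the route at 15.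

Further compounds
F1 | step 4 | (S)-1-(3,4,5-trimethoxyphenyl)prop-2-en-1-yl acetate | C=C[C@H](OC(C)=O)c1cc(OC)c(OC)c(OC)c1
F2 | step 4 | (S)-1-(3,4,5-trimethoxyphenyl)prop-2-en-1-ol | C=C[C@H](O)c1cc(OC)c(OC)c(OC)c1
F3 | step 4 | 4-hydroxy-5-iodo-2-methoxybenzonitrile | COc1cc(O)c(I)cc1C#N
F0 | step 2 | none | none
F4 | step 6 | 1-[(2R,3R)-6-methoxy-3-methyl-2-(3,4,5-trimethoxyphenyl)-2,3-dihydro-1-benzofuran-5-yl]propan-1-ol (mixture of carbinol epimers) | CCC(O)c1cc2c(cc1OC)O[C@@H](c1cc(OC)c(OC)c(OC)c1)[C@@H]2C
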